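Retrosynthesis: the bond from the exocyclic carbon C6 to its dibromohydroxyphenyl ring is cut last, giving methylidene butenolide 7 and diazonium salt 9. Compound 7 is then cut at C5=C6 (dehydration of lactol 6) and at C3=C4 and O1–C5 (aldol condensation and lactol closure from aryl acetone 2 and glyoxylic acid 3).
Forward: dibrominate the phenol, close the furan-2(5H)-one ring (O1, C2–C5) by aldol condensation and lactol formation, dehydrate to the exocyclic C5=C6 alkene, then attach the second aryl ring at C6.
Enabling feature: C6 is the open terminus of the O1–C5=C6 enol-lactone unit of the furanone ring and C5 carries no hydrogen, so an arylpalladium can add only at C6 and can eliminate only back to C5=C6.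
Both carbons to be joined are nucleophilic in their parent forms (C6 of the enol lactone; the para carbon of a 2,6-dibromophenol). The phenol carbon is polarity-reversed as a diazonium group, which leaves as N2 and reacts ahead of all four C–Br bonds, so no protecting group is needed.
Stereochemistry: the target has no stereocentre; the Z geometry of C5=C6 comes from the syn β-hydride elimination of the key step and is also the thermodynamically preferred geometry.

Key step: step 5

Assumption: 9 can be isolated and used as its protonated tetrafluoroborate salt; base is kept away from it because deprotonation of its acidic phenol would give the less reactive quinone diazide.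

Step 1
Reactants: 1 4-hydroxyphenylacetone [1-(4-hydroxyphenyl)propan-2-one]
Product: 2 1-(3,5-dibromo-4-hydroxyphenyl)propan-2-one
Conditions: NBS (2.05 equiv), MeCN, 0 °C to rt
Reagents that add atoms: N-bromosuccinimide, O=C1CCC(=O)N1Br
Why: Electrophilic aromatic bromination of the phenol at both positions ortho to OH (para is blocked) should be far faster than α-bromination of the ketone, because N-bromosuccinimide releases no HBr to catalyse enolisation.

Step 2
Reactants: 2 1-(3,5-dibromo-4-hydroxyphenyl)propan-2-one; 3 glyoxylic acid monohydrate
Product: 6 4-(3,5-dibromo-4-hydroxyphenyl)-5-hydroxy-5-methylfuran-2(5H)-one (racemic lactol), via aldol adduct 4 (not isolated), via Z keto acid 5 (not isolated)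
Conditions: 85% H3PO4, 80 °C
Reagents that add atoms: none
Why: Acid-catalysed crossed aldol condensation through the more substituted, aryl-conjugated enol at the benzylic CH2, followed by ring-chain tautomerism of the Z γ-keto acid to the lactol, should give 6, whose C5 stereocentre is formed racemic and is removed in step 3.

Step 3
Reactants: 6 4-(3,5-dibromo-4-hydroxyphenyl)-5-hydroxy-5-methylfuran-2(5H)-one
Product: 7 4-(3,5-dibromo-4-hydroxyphenyl)-5-methylidenefuran-2(5H)-one
Conditions: P2O5, CH2Cl2, reflux; product used promptly
Reagents that add atoms: none
Why: Acid-promoted dehydration (E1) of the tertiary lactol through the C5 acyloxycarbenium ion can only place the new double bond toward the methyl group, the sole neighbour of C5 that carries hydrogen, so the exocyclic C5=C6 alkene is the only possible product.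

Step 4
Reactants: 8 4-amino-2,6-dibromophenol
Product: 9 3,5-dibromo-4-hydroxybenzenediazonium tetrafluoroborate
Conditions: NaNO2, 48% aq. HBF4, 0 °C; filter, wash with cold Et2O
Reagents that add atoms: sodium nitrite, [Na+].[O-]N=O; tetrafluoroboric acid, [H+].F[B-](F)(F)F
Why: Standard diazotisation of an aniline in a non-nucleophilic acid should precipitate the tetrafluoroborate salt from the strongly acidic medium that keeps the phenol protonated.

Step 5
Reactants: 7 4-(3,5-dibromo-4-hydroxyphenyl)-5-methylidenefuran-2(5H)-one; 9 3,5-dibromo-4-hydroxybenzenediazonium tetrafluoroborate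
Product: 10 rubrolide A
Conditions: Pd(OAc)2 (5 mol %), MeCN, 25–40 °C, no base
Reagents that add atoms: none
Why: Zerovalent palladium, formed in situ from Pd(OAc)2, inserts into the C–N2+ bond of 9 with loss of N2 to give a cationic arylpalladium species that binds the exocyclic C5=C6 bond of 7, transfers the aryl group to the terminal carbon C6 by syn migratory insertion (palladium moving to C5, where it is held as an η3-allyl over C5–C4–C3) and leaves by syn β-hydride elimination. The closest known reaction type is the base-free Heck–Matsuda arylation of 1,1-disubstituted terminal alkenes such as α-methylene lactones and enol esters with phenol diazonium salts. No ring is closed and no stereocentre is formed, the only stereochemical element being the geometry of C5=C6. Since C5 has no hydrogen and its other neighbours are O1 and the sp2 carbon C4, the only β-hydrogens are the two on C6, so the double bond can only re-form between C5 and C6, and the elimination rotamer that keeps the incoming aryl group away from the C4 aryl ring leads to the Z isomer, which is also the thermodynamic one toward which any E isomer should equilibrate under the acid released. The step needs selectivity for C–N2+ over four C–Br bonds (secured because ligand-free palladium does not insert into aryl bromides at 25–40 °C), for the exocyclic alkene over the trisubstituted, carbonyl-conjugated C3=C4 bond (secured by sterics and by C6 being the open terminus of the dienyl lactone), and for C–C coupling in the presence of two free phenols (secured by the absence of base and by every ortho and para position of both phenols being substituted, which blocks azo coupling).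

Compound list
1 | 4-hydroxyphenylacetone, 1-(4-hydroxyphenyl)propan-2-one | CC(=O)Cc1ccc(O)cc1 | starting material
2 | 1-(3,5-dibromo-4-hydroxyphenyl)propan-2-one | CC(=O)Cc1cc(Br)c(O)c(Br)c1 | intermediate
3 | glyoxylic acid monohydrate (2,2-dihydroxyacetic acid) | OC(O)C(=O)O | starting material
4 | 3-(3,5-dibromo-4-hydroxyphenyl)-2-hydroxy-4-oxopentanoic acid (aldol adduct, diastereomer mixture, not isolated) | CC(=O)C(c1cc(Br)c(O)c(Br)c1)C(O)C(=O)O | intermediate
5 | (2Z)-3-(3,5-dibromo-4-hydroxyphenyl)-4-oxopent-2-enoic acid (not isolated) | OC(=O)/C=C(\C(C)=O)c1cc(Br)c(O)c(Br)c1 | intermediate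
6 | 4-(3,5-dibromo-4-hydroxyphenyl)-5-hydroxy-5-methylfuran-2(5H)-one (racemic) | CC1(O)OC(=O)C=C1c2cc(Br)c(O)c(Br)c2 | intermediate
7 | 4-(3,5-dibromo-4-hydroxyphenyl)-5-methylidenefuran-2(5H)-one | C=C1OC(=O)C=C1c2cc(Br)c(O)c(Br)c2 | intermediate
8 | 4-amino-2,6-dibromophenol | Nc1cc(Br)c(O)c(Br)c1 | starting material
9 | 3,5-dibromo-4-hydroxybenzenediazonium tetrafluoroborate | Oc1c(Br)cc(cc1Br)[N+]#N.F[B-](F)(F)F | intermediate
10 | rubrolide A, (5Z)-4-(3,5-dibromo-4-hydroxyphenyl)-5-[(3,5-dibromo-4-hydroxyphenyl)methylidene]furan-2(5H)-one | O=C1C=C(c2cc(Br)c(O)c(Br)c2)/C(=C/c2cc(Br)c(O)c(Br)c2)O1 | target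

Total step count: 5. Longest linear sequence: 4 steps (1 → 2 → 6 → 7 → 10); 9 is made in one step from 8 and joins in step 5.

Steps most likely to fail

Step 5. The diazonium salt may lose its phenolic proton and stall as the quinone diazide. The acid released may oligomerise or hydrate the enol lactone faster than carbopalladation occurs, and the E/Z mixture may not converge fully. The fallback sets out from 7, reverses the roles of the partners (C6 becomes the halide) and comes back at 10. Addition of Br2 (CH2Cl2, 0 °C) across C5=C6 should give 5-bromo-5-(bromomethyl)-4-(3,5-dibromo-4-hydroxyphenyl)furan-2(5H)-one F1. Dehydrobromination with Et3N (CH2Cl2, 0 °C) should give (5Z)-5-(bromomethylidene)-4-(3,5-dibromo-4-hydroxyphenyl)furan-2(5H)-one F2. Suzuki–Miyaura coupling of F2 with 4-hydroxyphenylboronic acid (Pd(PPh3)4, CsF, THF, 50 °C) should give (5Z)-4-(3,5-dibromo-4-hydroxyphenyl)-5-[(4-hydroxyphenyl)methylidene]furan-2(5H)-one F3 with retention of geometry; the activated vinyl bromide is expected to react ahead of the hindered aryl bromides that flank the phenol. Dibromination with NBS (2 equiv, MeCN, 0 °C) at the two free positions ortho to the only unsubstituted phenol should then give 10.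

Step 3. The cross-conjugated methylidene butenolide may dimerise or oligomerise under hot acidic dehydrating conditions or on concentration, and the phenol may be phosphorylated. The fallback sets out from 9, builds the exocyclic alkene under cold conditions by a Peterson olefination, and comes back at 7; it also replaces steps 1 and 2, so both aryl rings would come from 9. Heck–Matsuda arylation of maleic anhydride with 9 (Pd(OAc)2, MeCN, 60 °C) should give 3-(3,5-dibromo-4-hydroxyphenyl)furan-2,5-dione F4. Addition of TMSCH2MgCl (2.5 equiv, THF, −78 °C) should give 4-(3,5-dibromo-4-hydroxyphenyl)-5-hydroxy-5-[(trimethylsilyl)methyl]furan-2(5H)-one F5. The first equivalent forms the magnesium phenoxide, whose donation through the aryl ring deactivates the remote, vinylogous carbonyl, so addition is expected at the carbonyl next to the aryl-bearing carbon. Acid-induced Peterson elimination (cat. TFA, CH2Cl2, 0 °C) should then give 7.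

Step 2. Enolisation of the hindered, electron-poor brominated ketone may be slow and unselective, so that aldol at the methyl group competes. Hot acid may also cause loss or migration of bromine on the phenol ring. The fallback sets out from 1, reverses the order of ring formation and halogenation, and comes back at 6. Condensation of 1 with 3 (85% H3PO4, 80 °C) should give 5-hydroxy-4-(4-hydroxyphenyl)-5-methylfuran-2(5H)-one F6. Bromination of F6 with NBS (2.05 equiv, MeCN, 0 °C) at both positions ortho to the phenol OH should then give 6; no enolisable benzylic ketone is present at that stage. If the site of the aldol reaction itself is the problem, the fallback for step 3 serves, since it avoids the aldol altogether.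

Further compounds
F1 | step 5 | 5-bromo-5-(bromomethyl)-4-(3,5-dibromo-4-hydroxyphenyl)furan-2(5H)-one (racemic) | BrCC1(Br)OC(=O)C=C1c2cc(Br)c(O)c(Br)c2
F2 | step 5 | (5Z)-5-(bromomethylidene)-4-(3,5-dibromo-4-hydroxyphenyl)furan-2(5H)-one | O=C1C=C(c2cc(Br)c(O)c(Br)c2)/C(=C/Br)O1
F3 | step 5 | (5Z)-4-(3,5-dibromo-4-hydroxyphenyl)-5-[(4-hydroxyphenyl)methylidene]furan-2(5H)-one | O=C1C=C(c2cc(Br)c(O)c(Br)c2)/C(=C/c3ccc(O)cc3)O1
F4 | step 3 | 3-(3,5-dibromo-4-hydroxyphenyl)furan-2,5-dione | O=C1OC(=O)C(c2cc(Br)c(O)c(Br)c2)=C1
F5 | step 3 | 4-(3,5-dibromo-4-hydroxyphenyl)-5-hydroxy-5-[(trimethylsilyl)methyl]furan-2(5H)-one (racemic) | C[Si](C)(C)CC1(O)OC(=O)C=C1c2cc(Br)c(O)c(Br)c2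
F6 | step 2 | 5-hydroxy-4-(4-hydroxyphenyl)-5-methylfuran-2(5H)-one (racemic) | CC1(O)OC(=O)C=C1c2ccc(O)cc2
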